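The runs come from a simulation with constants of no real substance, noise included.

| flask | starting material | free catalyst | impurity | remark | time |
|---|---|---|---|---|---|
| east | 0.082 M | 0.77 mM | 0.13 mM | run made earlier |  |
| south | 0.15 M | 0.77 mM | 0.13 mM | run made earlier |  |
| west | 0.23 M | 0.77 mM | 0.13 mM | run made earlier |  |
| autumn | 0.25 M | 0.77 mM | 0.13 mM |  | 2.5 min |
| dawn | 0.080 M | 0.77 mM | 0.13 mM |  | 2.5 min |

| run | time / s | product / % | starting material / % |
|---|---|---|---|
| east | 10.0 | 63.4 | 12.1 |
| east | 25.0 | 74.5 | 0 |
| east | 50.0 | 73.8 | 0 |
| east | 80.0 | 75.3 | 0 |
| east | 120 | 75.3 | 0 |
| south | 10.0 | 51.7 | 11.7 |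
| south | 25.0 | 59.2 | 2.9 |
| south | 50.0 | 60.5 | 1.6 |
| south | 80.0 | 60.6 | 0 |
| south | 120 | 62.1 | 0.6 |
| west | 10.0 | 42.8 | 9.2 |
| west | 15.0 | 46.8 | 2.1 |
| west | 30.0 | 48.4 | 0 |
| west | 60.0 | 49.6 | 0.7 |
| west | 120 | 48.9 | 0 |

(scatter of a reading: 1 percentage point)

1. which of the two ends with the higher amount of product, in percent of the starting material charged ("neither" if they lie within 2 percentage points) (autumn / dawn / neither)
2. product at the end, in percent of the starting material charged, autumn
3. product at the end, in percent of the starting material charged, dawn

1. Slowness is what we want to measure: how slow is the productive route beside whatever else takes starting material? Over the last three readings the product averages 74.8% in east, 61.1% in south and 49.0% in west. Catalyst and impurity charges stay the same, while the starting material changes.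

2. We follow one molecule of starting material to a fork, a question of selectivity. We take the productive route as first order in [starting material] and the loss as second order, so the chance of product is K/(K+[starting material]), with K to be read from the runs.

3. There are two extreme flasks. If every molecule met the fork at full charge, the yield would be K/(K+charge). If every molecule met it in a nearly empty flask, the yield would be 100%. The real flask runs from the first state to the second, so we take half the charge as the typical fork: yield = K/(K+charge/2).

4. South then reads 0.118 M for K, the even-odds concentration, the [starting material] at which a molecule has equal chances at the fork. East reads 0.122 M and west 0.110 M, lower than east but close enough for us to carry the south value.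

5. For autumn, the full-charge extreme gives 32.0% and the half-charge rule 48.5%. For dawn, the rule gives 74.6%, so we expect autumn to end lower. The time allowed, 2.5 min, is longer than the last readings at 120 s.

6. The forecast says dawn ends higher, with 46.5% for autumn and 75.5% for dawn, on the grounds of “a side reaction of about second order in starting material”. Our autumn estimate stands higher than the forecast's by 2 percentage points, our dawn estimate lower by 0.90 points.

7. The flask gives 47.5% for autumn and 75.4% for dawn, so dawn ends higher.

    starting material + free catalyst → catalyst intermediate (k = 290 L mol⁻¹ s⁻¹)
    catalyst intermediate → free catalyst + product (k = 66.0 s⁻¹)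
    free catalyst + impurity → spent catalyst (k = 6400 L mol⁻¹ s⁻¹)
    2 starting material → homo dimer (k = 0.700 L mol⁻¹ s⁻¹)

Taking away the turning of two starting material into homo dimer lifts autumn from 47.5% to 100%, so that step is the main reason for autumn's shortfall. A changed catalyst charge is one way for the forecast's autumn figure to fail: at 0.622 mM or 0.954 mM of free catalyst instead of 0.77 mM, autumn's product lies 5 points from 47.5%, and K was read at 0.77 mM. In the neighbour, dawn with 0.048 M of starting material, the half-charge rule with K gives 83.1%; the flask gives 84.0%.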